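## Analysis of the target

The target 13 is 3,4,6-tribromo-5-[(methylsulfonyl)methyl]benzene-1,2-diol, a single benzene ring in which all six positions are substituted. With the ring numbered C1 (CH2SO2CH3), C2 (Br), C3 (OH), C4 (OH), C5 (Br), C6 (Br), no ring hydrogen remains. There is no stereocentre and no other element of chirality, so nothing stereochemical has to be carried to the end. The sensitive parts are the catechol, which is easily oxidised to the ortho-quinone (fastest as its anion in air), and the benzylic sulfone, whose CH2 is acidic. Because the C4 hydroxyl is para to C1, a phenoxide can also expel sulfinate through a quinone methide. Halogen regiochemistry is not the difficulty, since every free position is brominated; the real problem is to reach a 4-substituted catechol with the sulfonylmethyl arm in place and to account for the oxidation level of the ring without a harsh dehydrogenation. The strategy rests on reading C2–C3–C4–C5, with its vicinal oxygens on C3 and C4, as a butadiene oxygenated on both inner carbons and C1/C6 as a two-carbon unit. C1 carries the arm, and C6, which ends as C–Br, is free to carry a temporary sulfonyl group that activates the alkene and later leaves as sulfinate.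

## Retrosynthetic reasoning

**13 ⇒ 12.** The three C–Br bonds at C2, C5 and C6 are cut first, giving 4-[(methylsulfonyl)methyl]benzene-1,2-diol 12. Every position not occupied by oxygen or the arm is brominated, so exhaustive electrophilic bromination needs no regiocontrol. C2 and C5 are ortho and C6 is para to a hydroxyl, so all three are activated. Leaving the halogens to the end keeps them out of the cycloaddition and the elimination. The forward step has to brominate three times without leaving the ring at the quinone level and without touching the benzylic sulfone.

**12 ⇒ 11 ⇒ 10 ⇒ 9.** Catechol 12 is the aromatic tautomer of ene-dione 11 (carbonyls at C3 and C4, C5=C6, sp3 C1 and C2). Returning a sulfonyl group to C6 gives dione 10, in which that group is β to the C4 carbonyl. Dione 10 is the two-electron oxidation product of the enediol bis-silyl ether 9. No ring bond is cut here. The gain is that C1, C2, C5 and C6 become sp3 carbons of a cyclohexene, and that one of the two unsaturations needed for aromaticity is supplied by a leaving group instead of an oxidant. The forward sequence must stop the oxidation at the dione. It must also expel only the ring sulfonyl group: the arm sulfonyl sits on a carbon γ to the C3 carbonyl and cannot undergo β-elimination.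

**9 ⇒ 7 + 8.** The C1–C2 and C5–C6 bonds are cut. This is the only pair of ring bonds that separates a symmetric four-carbon piece holding both oxygens, diene 8, from a two-carbon piece holding everything else, alkene 7. The symmetry of 8 removes regiochemistry, and the sulfonyl group at the future C6 is the activating group of the dienophile. The forward reaction is a thermal [4+2] cycloaddition that has to be faster than loss of the silyl enol ethers.

**7 ⇒ 6 ⇒ 5.** The double bond of 7 comes from β-elimination of mesylate 6, made from alcohol 5. Because 5 is symmetric, elimination toward either side gives the same alkene. Later migration of the double bond between the allyl and vinyl sulfone positions only regenerates 7.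

**5 ⇒ 4 ⇒ 1 + 2.** The two C–S bonds are cut. Sulfur is the good nucleophile at the thiolate level, so both sulfur atoms are introduced as sulfides from epichlorohydrin 1 and two equivalents of sodium thiomethoxide 2, through epoxide 3, giving the bis-sulfide alcohol 4. Sulfur is then oxidised to the bis-sulfone 5. Compound 1 supplies the three carbons with the oxygen already on the central one.

## Alternatives that were turned down

Alternative 1: The ring is cut at C2–C3 and C4–C5. Carbons C5, C6, C1 and C2, with all three bromines and the arm, come from 2,3,5-tribromo-4-[(methylsulfonyl)methyl]thiophene 1,1-dioxide A2, and the two oxygenated carbons from vinylene carbonate A3. Cycloaddition across the α-carbons of A2 and cheletropic loss of the sulfonyl bridge would give the cis-fused dihydrobenzodioxolone A1.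
- For it: the halogen pattern is fixed before the ring forms, so no oxidation-prone catechol is exposed to a halogenating agent, and gas loss makes the cycloaddition irreversible. On this point it is stronger than the chosen route.
- Against it: A1 is one oxidation level short. cis-Dihydrodiol derivatives of this kind aromatise most easily by β-elimination of one oxygen, which would lose a hydroxyl, so the required dehydrogenation must compete with that. A2 needs a multistep heterocycle synthesis and S-oxidation of a very electron-poor thiophene, and its CH2 between a sulfonyl group and the diene invites tautomerisation and dimerisation. A3 is a sluggish dienophile.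
- Comparison: the chosen strategy has no regiochemical problem to solve in the bromination, takes its oxidation level from the departing sulfinate, and is about two steps shorter from bulk chemicals.

Alternative 2: The C3–C4 bond between the two oxygenated carbons is cut, leading to 3-[(methylsulfonyl)methyl]hexanedial A4. A carbene-catalysed benzoin cyclisation would give the acyloin 2-hydroxy-5-[(methylsulfonyl)methyl]cyclohexan-1-one A5.
- For it: the ring closure is catalytic, runs near room temperature and involves no hydrolytically labile group. All regio- and stereoisomers of A5 converge on the same arene. On mildness of the ring-forming step it is stronger than a 140 °C cycloaddition.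
- Against it: A5 is fully saturated, two oxidation levels below the catechol. An acyloin oxidation and a ring dehydrogenation by halogenation–dehydrohalogenation must follow. A 1,6-dialdehyde under basic carbene conditions can also close a five-membered ring by intramolecular aldol condensation. A4 is most simply made by cleaving a six-membered ring, which is then reclosed.
- Comparison: the chosen strategy builds the correct oxidation level into the cycloadduct and joins two fragments convergently, at a similar step count.

Alternative 3: The C1=C6 bond is cut, leading to 2-[(methylsulfonyl)methyl]octa-1,7-diene-4,5-diol A6. Ring-closing metathesis with second-generation Grubbs catalyst would give trans-4-[(methylsulfonyl)methyl]cyclohex-4-ene-1,2-diol A7 with loss of the two terminal methylene groups.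
- For it: metathesis to a cyclohexene is among the most dependable ring closures, and the new double bond is already an aromatic one. Double oxidation of the diol of A7 leads to a tautomer of the catechol, so the redox arithmetic closes. On reliability of the ring-forming step it is at least as strong as the chosen route.
- Against it: A6 is unsymmetrical, with a 1,1-disubstituted allyl sulfone end and a plain allyl end on a 1,2-diol. It needs stepwise assembly with differentiated allyl nucleophiles (five steps or more). Oxidising a 1,2-diol to the dione level risks C–C cleavage and consumes four electrons of stoichiometric oxidant. A ruthenium catalyst is required.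
- Comparison: the chosen strategy is shorter and convergent, needs no precious metal, and has half of the oxidation delivered by a leaving group.

Key step: step 4

Assumption: diene 8 is purchased and distilled before use; all chiral intermediates are racemic, which has no consequence because the target has no stereocentre.

## Route

Step 1
Reactants: 1 epichlorohydrin; 2 sodium thiomethoxide
Product: 4 1,3-bis(methylsulfanyl)propan-2-ol, via 2-[(methylsulfanyl)methyl]oxirane 3 (not isolated)
Conditions: NaSCH3 (2.1 equiv in total, aqueous), MeOH, 0 → 25 °C
Reagents that add atoms: sodium thiomethoxide (second equivalent of 2), C[S-].[Na+]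
Why: The first equivalent of thiolate attacks 1 by SN2 and the resulting chlorohydrin alkoxide recloses to epoxide 3; the second equivalent opens 3 at its terminal carbon, and protonation by the solvent gives the symmetric bis-sulfide alcohol, the standard outcome of epichlorohydrin with two equivalents of a thiolate.

Step 2
Reactants: 4 1,3-bis(methylsulfanyl)propan-2-ol
Product: 5 1,3-bis(methylsulfonyl)propan-2-ol
Conditions: 30% aq. H2O2 (4.4 equiv), Na2WO4·2H2O (2 mol%), MeOH–H2O, 0 → 55 °C
Reagents that add atoms: hydrogen peroxide, OO
Why: Tungstate-catalysed peroxide oxidation takes sulfides through sulfoxides to sulfones far faster than it touches an unactivated secondary alcohol at this temperature; the polar bis-sulfone should crystallise from the concentrated aqueous alcohol.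

Step 3
Reactants: 5 1,3-bis(methylsulfonyl)propan-2-ol
Product: 7 (E)-1,3-bis(methylsulfonyl)prop-1-ene, via mesylate 6 (not isolated)
Conditions: MsCl (1.15 equiv), Et3N (2.3 equiv), MeCN–CH2Cl2, 0 → 25 °C
Reagents that add atoms: none
Why: Mesylation followed by E1cB elimination through the acidic α-sulfonyl CH2 is the usual route from β-hydroxy sulfones to vinyl sulfones; the symmetric substrate gives one constitution, and the amine equilibrates the alkene to the more stable E isomer through the degenerate allyl/vinyl sulfone shift.

Step 4
Reactants: 7 (E)-1,3-bis(methylsulfonyl)prop-1-ene; 8 2,3-bis(trimethylsilyloxy)buta-1,3-diene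
Product: 9 trans-4-(methylsulfonyl)-5-[(methylsulfonyl)methyl]-1,2-bis(trimethylsilyloxy)cyclohex-1-ene (racemic)
Conditions: 8 (3 equiv), BHT (cat.), dry PhCl, 140 °C, sealed tube, Ar; then evaporation of volatiles
Reagents that add atoms: none
Why: This is a thermal normal-electron-demand Diels–Alder reaction in which the HOMO of the doubly oxygen-substituted diene 8 meets the LUMO of the sulfonyl-activated alkene 7 in a concerted, suprafacial-suprafacial [4+2] transition state. The closest known reaction type is the cycloaddition of 2-silyloxy- and 2,3-bis(silyloxy)butadienes with electron-poor alkenes, together with the use of vinyl sulfones as dienophiles. The six-membered carbocycle is closed by the cycloaddition itself: both new sigma bonds (C1–C2 and C5–C6 in the numbering of the target) form in the same step, so there is no separate ring-closing event and no ring-size alternative. The two new stereocentres at C4 and C5 of the cyclohexene are set relative to each other by the E geometry of 7, which a suprafacial addition transfers unchanged into a trans arrangement; with no chiral element present the adduct is racemic, and both centres are removed in step 5. The symmetric diene makes the two orientations of 7 identical, so there is no regiochemical issue, and the unsubstituted diene termini leave no endo/exo consequence. The selectivity that matters is kinetic chemoselectivity: cycloaddition has to be faster than protodesilylation of the silyl enol ethers and than oligomerisation of 7, which is secured by an aprotic, acid-free medium, excess diene, a radical inhibitor and the activation of the alkene by its own sulfonyl group reinforced by the inductive pull of the CH2SO2CH3 substituent. Prototropic shift of the double bond in 7 only regenerates 7, so no isomeric dienophile can intervene.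

Step 5
Reactants: 9 trans-4-(methylsulfonyl)-5-[(methylsulfonyl)methyl]-1,2-bis(trimethylsilyloxy)cyclohex-1-ene
Product: 12 4-[(methylsulfonyl)methyl]benzene-1,2-diol, via cyclohexane-1,2-dione 10 (not isolated), via cyclohex-3-ene-1,2-dione 11 (not isolated)
Conditions: Br2 (1.0 equiv), CH2Cl2, −78 → 0 °C; evaporation; then Et3N (2.5 equiv), degassed THF, 0 → 25 °C, Ar
Reagents that add atoms: none
Why: Bromine oxidation of acyloin-type 1,2-bis(silyloxy)alkenes to 1,2-diones with loss of two Me3SiBr is established chemistry; in 10 the ring sulfonyl group is β to a carbonyl, so amine-induced E1cB elimination of sulfinate gives 11, which enolises twice to the aromatic catechol. The arm sulfonyl group sits on a γ-carbon and cannot leave this way; low temperature, exclusion of air and a weak amine base keep the catechol from oxidation and from quinone-methide loss of the benzylic sulfinate.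

Step 6
Reactants: 12 4-[(methylsulfonyl)methyl]benzene-1,2-diol
Product: 13 3,4,6-tribromo-5-[(methylsulfonyl)methyl]benzene-1,2-diol
Conditions: Br2 (3.3 equiv), AcOH, 25 → 50 °C
Reagents that add atoms: bromine, BrBr
Why: Electrophilic aromatic bromination; each of the three free positions is ortho or para to a hydroxyl and the fourth is blocked by the arm, so exhaustive substitution needs no regiocontrol, as in the perbromination of simple catechols. A reductive aqueous work-up returns any ortho-quinone to the catechol.

## Compound list

1 | epichlorohydrin (2-(chloromethyl)oxirane, racemic) | ClCC1CO1 | starting material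
2 | sodium thiomethoxide | C[S-].[Na+] | starting material
3 | 2-[(methylsulfanyl)methyl]oxirane (racemic) | CSCC1CO1 | intermediate
4 | 1,3-bis(methylsulfanyl)propan-2-ol | CSCC(O)CSC | intermediate
5 | 1,3-bis(methylsulfonyl)propan-2-ol | CS(=O)(=O)CC(O)CS(C)(=O)=O | intermediate
6 | 1,3-bis(methylsulfonyl)propan-2-yl methanesulfonate | CS(=O)(=O)CC(OS(C)(=O)=O)CS(C)(=O)=O | intermediate
7 | (E)-1,3-bis(methylsulfonyl)prop-1-ene | CS(=O)(=O)C/C=C/S(C)(=O)=O | intermediate
8 | 2,3-bis(trimethylsilyloxy)buta-1,3-diene | C=C(O[Si](C)(C)C)C(=C)O[Si](C)(C)C | starting material
9 | trans-4-(methylsulfonyl)-5-[(methylsulfonyl)methyl]-1,2-bis(trimethylsilyloxy)cyclohex-1-ene (racemic, one enantiomer drawn) | C[Si](C)(C)OC1=C(O[Si](C)(C)C)C[C@H](S(C)(=O)=O)[C@@H](CS(C)(=O)=O)C1 | intermediate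
10 | trans-4-(methylsulfonyl)-5-[(methylsulfonyl)methyl]cyclohexane-1,2-dione (racemic, one enantiomer drawn) | O=C1C(=O)C[C@H](S(C)(=O)=O)[C@@H](CS(C)(=O)=O)C1 | intermediate
11 | 5-[(methylsulfonyl)methyl]cyclohex-3-ene-1,2-dione (racemic, one enantiomer drawn) | O=C1C(=O)C=C[C@@H](CS(C)(=O)=O)C1 | intermediate
12 | 4-[(methylsulfonyl)methyl]benzene-1,2-diol | CS(=O)(=O)Cc1ccc(O)c(O)c1 | intermediate
13 | 3,4,6-tribromo-5-[(methylsulfonyl)methyl]benzene-1,2-diol | CS(=O)(=O)Cc1c(Br)c(O)c(O)c(Br)c1Br | target

## Step count and risk

Total step count: 6. Longest linear sequence: 6 steps (1 to 13); diene 8 enters as a purchased reagent in step 4.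

**Step 4 (key step).** The cycloaddition may be slower than the degradation of the partners. The competing processes are protodesilylation of the silyl enol ethers of 8 and 9 by traces of protic material, and self-condensation of 7 through its acidic allylic CH2. The cause is that a 1,2-disubstituted vinyl sulfone is only a moderately reactive dienophile and 8 is not held s-cis. Fallback: setting out from 7, the diene is replaced by an s-cis-locked, hydrolytically more robust one. trans-4,5-Bis(bromomethyl)-2,2-dimethyl-1,3-dioxolane F1 is dehydrobrominated twice with KOtBu in THF to 2,2-dimethyl-4,5-dimethylidene-1,3-dioxolane F2. Cycloaddition of F2 with 7 in toluene at 80–110 °C should give the enediol acetonide trans-2,2-dimethyl-5-(methylsulfonyl)-6-[(methylsulfonyl)methyl]-4,5,6,7-tetrahydro-1,3-benzodioxole F3. Aqueous HCl in THF should hydrolyse the enol acetal to the acyloin 2-hydroxy-5-(methylsulfonyl)-4-[(methylsulfonyl)methyl]cyclohexan-1-one F4; either placement of its carbonyl leads on to the same dione. Dess–Martin periodinane should oxidise F4 to dione 10, where the fallback rejoins the route for the amine treatment of step 5.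

**Step 5.** Two processes threaten it. One is over-bromination at the enolisable α-positions of the dione. The other, once the catechol meets base, is air oxidation and expulsion of the benzylic sulfinate through a quinone methide. Fallback: setting out from 9, Bu4NF buffered with AcOH in THF removes both silyl groups and gives the acyloin F4 described under step 4. Et3N then induces loss of the ring sulfinate before any aromatic ring exists, with tautomerisation to 4-[(methylsulfonyl)methyl]cyclohexane-1,2-dione F5. F5 with Br2 (about 4.2 equiv) in AcOH should undergo α-bromination and dehydrobromination to the catechol and exhaustive ring bromination in one acidic operation. This is the classical halogenative aromatisation of cyclohexane-1,2-diones, and it rejoins the route at 13 without exposing a catechol to base.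

**Step 6.** Oxidation of the electron-rich catechol to the ortho-quinone may compete with substitution, and bromination may stall before the most hindered position next to the arm. Fallback: setting out from 12, the oxidation is made deliberate. Excess Br2 (5 equiv or more) in AcOH at 60 °C drives everything, through repeated HBr conjugate addition and re-oxidation, to 3,4,6-tribromo-5-[(methylsulfonyl)methyl]cyclohexa-3,5-diene-1,2-dione F6. F6 is then reduced in a separate operation with aqueous Na2S2O4 in EtOAc, rejoining at 13.

**Step 3.** Base-induced oligomerisation may occur: the allyl sulfonyl carbanion of the product can add to a second molecule of vinyl sulfone. E/Z mixtures may also form. Fallback: setting out from 4, the double bond is made at the sulfide oxidation level. O-Methylation (NaH, MeI, THF) gives 2-methoxy-1,3-bis(methylsulfanyl)propane F7. Lithium diisopropylamide (2.1 equiv, THF, −78 → 0 °C) eliminates methoxide and forms the thioallyl anion, which on protonation gives 1,3-bis(methylsulfanyl)prop-1-ene F8. Oxidation of F8 with H2O2 and Na2WO4·2H2O, as in step 2, then rejoins the route at 7, with the E isomer secured by crystallisation.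

## Further compounds

F1 | step 4 | trans-4,5-bis(bromomethyl)-2,2-dimethyl-1,3-dioxolane (racemic, one enantiomer drawn) | CC1(C)O[C@H](CBr)[C@@H](CBr)O1
F2 | step 4 | 2,2-dimethyl-4,5-dimethylidene-1,3-dioxolane | CC1(C)OC(=C)C(=C)O1
F3 | step 4 | trans-2,2-dimethyl-5-(methylsulfonyl)-6-[(methylsulfonyl)methyl]-4,5,6,7-tetrahydro-1,3-benzodioxole (racemic, one enantiomer drawn) | CC1(C)OC2=C(O1)C[C@H](S(C)(=O)=O)[C@@H](CS(C)(=O)=O)C2
F4 | step 4 | 2-hydroxy-5-(methylsulfonyl)-4-[(methylsulfonyl)methyl]cyclohexan-1-one (4,5-trans, carbinol epimers, one regioisomer drawn) | OC1C(=O)C[C@H](S(C)(=O)=O)[C@@H](CS(C)(=O)=O)C1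
F5 | step 5 | 4-[(methylsulfonyl)methyl]cyclohexane-1,2-dione (racemic) | CS(=O)(=O)CC1CCC(=O)C(=O)C1
F6 | step 6 | 3,4,6-tribromo-5-[(methylsulfonyl)methyl]cyclohexa-3,5-diene-1,2-dione | CS(=O)(=O)CC1=C(Br)C(=O)C(=O)C(Br)=C1Br
F7 | step 3 | 2-methoxy-1,3-bis(methylsulfanyl)propane | COC(CSC)CSC
F8 | step 3 | 1,3-bis(methylsulfanyl)prop-1-ene (E/Z mixture, E drawn) | CS/C=C/CSC
A1 | alternative 1 | cis-4,5,7-tribromo-6-[(methylsulfonyl)methyl]-3a,7a-dihydro-1,3-benzodioxol-2-one (racemic, one enantiomer drawn) | O=C1O[C@@H]2[C@H](O1)C(Br)=C(Br)C(CS(C)(=O)=O)=C2Br
A2 | alternative 1 | 2,3,5-tribromo-4-[(methylsulfonyl)methyl]thiophene 1,1-dioxide | O=S1(=O)C(Br)=C(Br)C(CS(C)(=O)=O)=C1Br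
A3 | alternative 1 | vinylene carbonate (1,3-dioxol-2-one) | O=C1OC=CO1
A4 | alternative 2 | 3-[(methylsulfonyl)methyl]hexanedial | O=CCC(CS(C)(=O)=O)CCC=O
A5 | alternative 2 | 2-hydroxy-5-[(methylsulfonyl)methyl]cyclohexan-1-one (one of the convergent isomers drawn) | CS(=O)(=O)C[C@H]1CC[C@H](O)C(=O)C1
A6 | alternative 3 | 2-[(methylsulfonyl)methyl]octa-1,7-diene-4,5-diol (relative configuration as in A7, racemic) | C=CC[C@@H](O)[C@H](O)CC(=C)CS(C)(=O)=O
A7 | alternative 3 | (1R*,2R*)-4-[(methylsulfonyl)methyl]cyclohex-4-ene-1,2-diol (trans, racemic) | C1[C@@H](O)[C@H](O)CC(CS(C)(=O)=O)=C1
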